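The trap I watched for was treating the ratio of the other capture product to the target as a constant of the chemistry. Both products come from one intermediate through rival partners, so I expected the ratio to follow [second nucleophile]/[first nucleophile].

| flask | substrate | second nucleophile | gas | remark | time |
|---|---|---|---|---|---|
| elm | 0.10 M | 0.60 M | 81 mM (held) | run made earlier |  |
| larch | 0.40 M | 0.60 M | 81 mM (held) | run made earlier |  |
| birch | 0.20 M | 1.2 M | 81 mM (held) | run made earlier |  |
| flask | 0.20 M | 0.600 M | 81 mM (held) |  | 12 h |

| run | time / h | other capture product / % | target / % | substrate / % |
|---|---|---|---|---|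
| elm | 1.50 | 11 | 20 | 44 |
| elm | 4.00 | 19 | 36 | 10 |
| elm | 8.00 | 22 | 37 | 0 |
| elm | 12.0 | 18 | 35 | 1 |
| larch | 1.50 | 14 | 18 | 45 |
| larch | 4.00 | 20 | 29 | 11 |
| larch | 8.00 | 23 | 35 | 0 |
| larch | 12.0 | 25 | 33 | 0 |
| birch | 1.50 | 21 | 15 | 43 |
| birch | 4.00 | 31 | 27 | 11 |
| birch | 8.00 | 33 | 29 | 0 |
| birch | 12.0 | 33 | 26 | 2 |

(each reading ± 2 percentage points)

1. ratio of other capture product to target at 6.0 min
2. ratio of other capture product to target at 1.0 h
3. ratio of other capture product to target at 12 h
4. which of other capture product and target there is more of at 12 h

- at the start none of first nucleophile is dissolved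
- steps under discussion: gas <-> first nucleophile; second nucleophile + intermediate -> other capture product; substrate -> intermediate; first nucleophile + intermediate -> target; intermediate -> solvolysis product; target -> over-reaction product; second nucleophile -> decomposition product

I therefore pooled the readings at 8.00 h and 12.0 h, when the substrate read at most 2%, and divided each run's ratio by its [second nucleophile]:

| run | substrate | second nucleophile | ratio per molar |
|---|---|---|---|
| elm | 0.10 M | 0.60 M | 0.926 M⁻¹ |
| birch | 0.20 M | 1.2 M | 1.00 M⁻¹ |
| larch | 0.40 M | 0.60 M | 1.18 M⁻¹ |

Elm and birch are two independent ways to one number, and they differ by 0.0740 M⁻¹, while one reading of the other capture product in elm carries about 9.09% of scatter. I trusted their mean, the capture quotient (a selectivity factor), which is late other capture product per target per molar second nucleophile: 0.963 M⁻¹.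

Larch stands higher by 0.217 M⁻¹, so I wrote the balance of the first nucleophile, which has a gain from the gas as well as a loss to the target. I could read no rate for that gain from these runs, so the target formed in larch did not show me a lower [first nucleophile]; I could not tell the gap from scatter, and I kept larch out of the mean. The flask has birch's substrate charge, and I reckoned its ratio at 12 h as 0.578, with the target ahead. I put no number on the early ratios, except that they should start higher, since no first nucleophile is dissolved at the start.

The forecast gave 2.9 at 6.0 min, 0.75 at 1.0 h and 0.62 at 12 h, a little above mine, with the target leading, and it read larch as showing that “dissolved first nucleophile is somewhat depleted by gas-transfer limits”.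

The flask gave 2.15, 0.700 and 0.632, with the target at 33.9% against 21.4% of the other capture product.

    gas ⇌ first nucleophile, rate k1*(csat - [first nucleophile]) (kL = 5.50 h⁻¹)
    second nucleophile + intermediate → other capture product (k = 57.0 M⁻¹ h⁻¹)
    substrate → intermediate (k = 0.540 h⁻¹)
    first nucleophile + intermediate → target (k = 830 M⁻¹ h⁻¹)
    intermediate → solvolysis product (k = 63.0 h⁻¹)
    target → over-reaction product (k = 0.0100 h⁻¹)
    second nucleophile → decomposition product (k = 9.00 × 10⁻⁵ h⁻¹)

A run with half the substrate and all other amounts as in the flask gave a ratio of 0.630 at 12 h. Carried to the neighbour charged with 1.5 M of second nucleophile, the capture quotient of 0.963 M⁻¹ gives a ratio of 1.44, and that neighbour stood at 1.57 at 12 h.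

The readings stem from a simulated flask on assumed constants, and the scatter is random.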